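## Retrosynthetic overview

1. Labels: C-a is the CH carrying isobutyl, C-b the ring-fusion CH next to CMe2, C-c the ring-fusion O–CH; unit A is the quinolinone on C-a, unit B the quinolinone on C-c.
2. Last bond: O(unit A)–C-c, by acid-mediated anti hydroalkoxylation of a 3-substituted dimethylpyranoquinolinone; that pyran comes from a lactol plus the 4-hydroxyquinolinone by Knoevenagel condensation and oxa-6π closure (C-c–C-3 of unit B, O–CMe2).
3. The lactol comes from an enol δ-lactone by partial reduction.
4. Key bond C-a–C-b: a carbene-bound enolate, generated from racemic prenal epoxide through its Breslow intermediate, adds to the quinolinone methide of unit A, which is assembled, parked as a sulfone and released in the same flask; this step fixes C-a.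
5. Ring order: pyridone ring of the common quinolinone (2,3-dimethoxyaniline + Meldrum's acid), then the central ring as δ-lactone, then the dimethylpyran ring, then the central ring re-closed as the cyclic ether.

Assumption: the (5aS,10bR) antipode of the triazolium salt is taken to give the (4S) lactone; if the facial sense is the reverse, the (5aR,10bS) salt is used and nothing else changes.

## Route

Step 1
Reactants: 1 2,3-dimethoxyaniline
Product: 3 2,3-dimethoxy-N-methylaniline, via N-methoxymethyl aminal 2 (not isolated)
Conditions: (CH2O)n (1.5 equiv), NaOMe (5 equiv), MeOH, 65 °C; then NaBH4 (1.5 equiv), 65 °C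
Reagents that add atoms: formaldehyde (used as paraformaldehyde), C=O
Why: Reductive N-monomethylation, in which the aniline condenses with formaldehyde under methoxide to the N-methoxymethyl aminal ether and NaBH4 reduces it (through the imine) to the secondary amine without over-alkylation; no stereocenter is formed.

Step 2
Reactants: 3 2,3-dimethoxy-N-methylaniline, 4 Meldrum's acid
Product: 6 4-hydroxy-7,8-dimethoxy-1-methylquinolin-2(1H)-one, via malonamic acid 5 (not isolated)
Conditions: toluene, 100 °C; then P2O5/MeSO3H (1:10 w/w), 70 °C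
Reagents that add atoms: none
Why: Aminolysis of Meldrum's acid with loss of acetone gives the malonamic acid, and the dehydrating acid then effects intramolecular Friedel–Crafts acylation at the only free ortho position (para to a methoxy group) followed by enolisation to the 4-hydroxy-2-quinolone; no stereocenter is formed.

Step 3
Reactants: 7 3-methylbut-2-enal
Product: 8 rac-3,3-dimethyloxirane-2-carbaldehyde
Conditions: 35% aq. H2O2 (1.2 equiv), NaOH (cat., pH 8–9), MeOH, 0 °C → rt; extracted into EtOAc, dried and kept as a cold stock solution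
Reagents that add atoms: hydrogen peroxide, OO
Why: Weitz–Scheffer nucleophilic epoxidation (conjugate addition of hydroperoxide, then ring closure); the racemate is sufficient because the epoxide CH becomes sp2 in step 4.

Step 4
Reactants: 6 4-hydroxy-7,8-dimethoxy-1-methylquinolin-2(1H)-one, 9 3-methylbutanal, 10 sodium benzenesulfinate, 8 rac-3,3-dimethyloxirane-2-carbaldehyde
Product: 13 (4S)-3-(2-hydroxypropan-2-yl)-7,8-dimethoxy-6-methyl-4-(2-methylpropyl)-3,4-dihydro-2H-pyrano[3,2-c]quinoline-2,5(6H)-dione, via quinolinone methide 11 (not isolated), via sulfone 12 (not isolated)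
Conditions: 9 (1.1 equiv), 10 (1.2 equiv), CF3CO2H (1.5 equiv), 4 Å molecular sieves, EtOAc, rt, 12 h; then, same flask, (5aS,10bR)-2-mesityl-5a,10b-dihydro-4H,6H-indeno[2,1-b][1,2,4]triazolo[4,3-d][1,4]oxazin-2-ium chloride (10 mol%), i-Pr2NEt (3 equiv), 0 °C → rt, 8 (1.5 equiv in EtOAc) added over 4 h
Reagents that add atoms: none
Why: Proposed new method: in the acidic first stage a Knoevenagel condensation gives methide 11, which the benzenesulfinic acid liberated from 10 traps by sulfa-Michael addition faster than a second quinolinone can add, so that all of 6 is parked as sulfone 12 before any base is present; the amine base then expels sulfinate to release oxadiene 11 gradually while the carbene adds to the aldehyde of 8 to give the Breslow intermediate (an acyl anion equivalent), whose epoxide opens to a β-alkoxy azolium enolate, so that the formerly electrophilic epoxide carbon becomes the nucleophile and bonds to the electrophilic methide carbon of 11 in an endo inverse-demand oxa-Diels–Alder (Michael–lactonisation) step that releases the carbene; the aminoindanol backbone shields one enolate face and thereby fixes C-4 as S (C-3 forms as an epimer mixture, 3,4-cis expected as major, and is erased in step 6), the closest known reactions being the carbene-catalysed redox esterification of epoxy aldehydes, the enantioselective azolium-enolate oxa-Diels–Alder reaction of α-chloroaldehydes with enones, and carbene catalysis on methides released from sulfone precursors by base.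

Step 5
Reactants: 13 (4S)-3-(2-hydroxypropan-2-yl)-7,8-dimethoxy-6-methyl-4-(2-methylpropyl)-3,4-dihydro-2H-pyrano[3,2-c]quinoline-2,5(6H)-dione
Product: 14 (4S)-2-hydroxy-3-(2-hydroxypropan-2-yl)-7,8-dimethoxy-6-methyl-4-(2-methylpropyl)-2,3,4,6-tetrahydro-5H-pyrano[3,2-c]quinolin-5-one
Conditions: i-Bu2AlH (2.2 equiv), CH2Cl2, −78 °C; aq. KNaC4H4O6 (potassium sodium tartrate)
Reagents that add atoms: none
Why: Partial lactone reduction, in which the first hydride equivalent is consumed by the tertiary alcohol and the second stops at the tetrahedral aluminium hemiacetal at −78 °C while the vinylogous amide carbonyl of the quinolone is untouched; C-4 is unaffected and the new anomeric centre is inconsequential.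

Step 6
Reactants: 14 (4S)-2-hydroxy-3-(2-hydroxypropan-2-yl)-7,8-dimethoxy-6-methyl-4-(2-methylpropyl)-2,3,4,6-tetrahydro-5H-pyrano[3,2-c]quinolin-5-one, 6 4-hydroxy-7,8-dimethoxy-1-methylquinolin-2(1H)-one
Product: 17 CNP0275598.1 (target; C-a S; C-b S; C-c R), via oxatriene 15 (not isolated), via dimethylpyran 16 (not isolated)
Conditions: 6 (1.05 equiv), ethylenediammonium diacetate (20 mol%), toluene, 60 °C; then CF3CO2H (1 equiv), CH2Cl2 (0.005 M), −20 → 0 °C
Reagents that add atoms: none
Why: The ring-opened aldehyde of 14 undergoes Knoevenagel condensation with 6 and E1cB loss of the tertiary hydroxyl to oxatriene 15, which closes by oxa-6π electrocyclisation to pyran 16 (the flindersine-type annulation), and acid then protonates C-3 of 16 on the face opposite the unit A quinolinone of the (S) side chain, held in its allylic-strain-minimised conformer (C-a–H eclipsing the C-b–CMe2 bond), while the enol oxygen captures the resulting benzylic cation at C-4 from its own face, a net anti hydroalkoxylation that gives the cis ring fusion with isobutyl trans to CMe2 (C-b S, C-c R).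

## Compound list

1 | 2,3-dimethoxyaniline | COc1cccc(N)c1OC | starting material
2 | N-(methoxymethyl)-2,3-dimethoxyaniline | COCNc1cccc(OC)c1OC | intermediate
3 | 2,3-dimethoxy-N-methylaniline | CNc1cccc(OC)c1OC | intermediate
4 | Meldrum's acid (2,2-dimethyl-1,3-dioxane-4,6-dione) | CC1(C)OC(=O)CC(=O)O1 | starting material
5 | 3-[(2,3-dimethoxyphenyl)(methyl)amino]-3-oxopropanoic acid | COc1cccc(N(C)C(=O)CC(=O)O)c1OC | intermediate
6 | 4-hydroxy-7,8-dimethoxy-1-methylquinolin-2(1H)-one | COc1ccc2c(O)cc(=O)n(C)c2c1OC | intermediate
7 | 3-methylbut-2-enal (prenal) | CC(C)=CC=O | starting material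
8 | rac-3,3-dimethyloxirane-2-carbaldehyde | CC1(C)OC1C=O | intermediate
9 | 3-methylbutanal (isovaleraldehyde) | CC(C)CC=O | starting material
10 | sodium benzenesulfinate | [Na+].[O-]S(=O)c1ccccc1 | starting material
11 | 7,8-dimethoxy-1-methyl-3-(3-methylbutylidene)quinoline-2,4(1H,3H)-dione | COc1ccc2C(=O)C(=CCC(C)C)C(=O)N(C)c2c1OC | intermediate
12 | rac-4-hydroxy-7,8-dimethoxy-1-methyl-3-[3-methyl-1-(phenylsulfonyl)butyl]quinolin-2(1H)-one | COc1ccc2c(O)c(C(CC(C)C)S(=O)(=O)c3ccccc3)c(=O)n(C)c2c1OC | intermediate
13 | (4S)-3-(2-hydroxypropan-2-yl)-7,8-dimethoxy-6-methyl-4-(2-methylpropyl)-3,4-dihydro-2H-pyrano[3,2-c]quinoline-2,5(6H)-dione (C-3 epimers) | COc1ccc2c3c(c(=O)n(C)c2c1OC)[C@@H](CC(C)C)C(C(C)(C)O)C(=O)O3 | intermediate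
14 | (4S)-2-hydroxy-3-(2-hydroxypropan-2-yl)-7,8-dimethoxy-6-methyl-4-(2-methylpropyl)-2,3,4,6-tetrahydro-5H-pyrano[3,2-c]quinolin-5-one (C-2 and C-3 epimers) | COc1ccc2c3c(c(=O)n(C)c2c1OC)[C@@H](CC(C)C)C(C(C)(C)O)C(O)O3 | intermediate
15 | 3-[(3S)-3-(4-hydroxy-7,8-dimethoxy-1-methyl-2-oxo-1,2-dihydroquinolin-3-yl)-5-methyl-2-(propan-2-ylidene)hexylidene]-7,8-dimethoxy-1-methylquinoline-2,4(1H,3H)-dione | COc1ccc2c(O)c(c(=O)n(C)c2c1OC)[C@@H](CC(C)C)C(=C(C)C)C=C1C(=O)c2ccc(OC)c(OC)c2N(C)C1=O | intermediate
16 | 3-[(1S)-1-(4-hydroxy-7,8-dimethoxy-1-methyl-2-oxo-1,2-dihydroquinolin-3-yl)-3-methylbutyl]-7,8-dimethoxy-2,2,6-trimethyl-2,6-dihydro-5H-pyrano[3,2-c]quinolin-5-one | COc1ccc2c(O)c(c(=O)n(C)c2c1OC)[C@@H](CC(C)C)C1=Cc2c(c3ccc(OC)c(OC)c3n(C)c2=O)OC1(C)C | intermediate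
17 | CNP0275598.1: cis-fused bis(pyranoquinolinone), C-a (isobutyl CH) S, C-b (ring-fusion CH next to CMe2) S, C-c (ring-fusion O–CH) R | COc1ccc2c3c(c(=O)n(C)c2c1OC)[C@@H](CC(C)C)[C@H]1[C@@H](O3)c2c(c3ccc(OC)c(OC)c3n(C)c2=O)OC1(C)C | target

## Step count and risks

Total step count: 6. Longest linear sequence: 5 steps (steps 1, 2, 4, 5, 6); step 3 is a one-step side branch.

Most likely to fail, in this order:

Step 4. The epoxide-derived enolate may collapse to the acyl azolium or lose acetone by retro-aldol before it meets 11, 11 can sequester the carbene, and the leftovers of the first stage (a little 9, extra sulfinate) share the flask with the catalyst. The fallback sets out from 6 and comes back at 13. Compound 6 is condensed with 9 and 10 in HCO2H and EtOH/H2O (1:1) at rt, and the sulfone 12 that precipitates is filtered off and dried. Compound 12 is then treated with sodium 2-chloro-1-hydroxyethanesulfonate (the bisulfite adduct of chloroacetaldehyde), the same triazolium salt and K2CO3 in toluene/water. The unsubstituted azolium enolate (again born from the Breslow intermediate of an α-chloroaldehyde) adds to 11 and gives the lactone without the hydroxypropyl group, (4S)-7,8-dimethoxy-6-methyl-4-(2-methylpropyl)-3,4-dihydro-2H-pyrano[3,2-c]quinoline-2,5(6H)-dione F1. F1 is then deprotonated with LiN(i-Pr)2 in THF at −78 °C and the lactone enolate is trapped with acetone, anti to the isobutyl group, to give 13.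

Step 6. The final cyclisation may give the trans-fused isomer or the C-b epimer, and 14 may undergo retro-aldol or form a bis-quinolinone adduct. The fallback sets out from 13 (with 6) and comes back at 17. Saponification of 13 with LiOH gives the β-hydroxy acid F3, and decarboxylative dehydration with N,N-dimethylformamide dineopentyl acetal in toluene at 110 °C gives the trisubstituted alkene F4. Separately, 6 with HC(OEt)3 in Ac2O gives the ethoxymethylidene dione F5. Heating F4 with F5 in toluene with removal of ethanol exchanges the ethoxy group for the enol oxygen of F4 to give the tethered oxadiene F6. F6 undergoes an intramolecular inverse-demand hetero-Diels–Alder reaction onto the Me2C=CH alkene; the concerted suprafacial addition through the aryl-type tether gives the cis fusion, and the C–H-eclipsed allylic conformer places isobutyl trans to CMe2, giving 17.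

Step 5. The enol lactone has a very good leaving group, so the aluminium hemiacetal may collapse and over-reduce. The fallback sets out from 13 and comes back at 14. Exhaustive reduction with LiBH4 in THF gives the ring-opened diol F2. Selective oxidation of its primary alcohol with SO3·pyridine, DMSO and Et3N gives the hydroxy aldehyde, which closes onto the enol oxygen to give 14.

## Further compounds

F1 | step 4 | (4S)-7,8-dimethoxy-6-methyl-4-(2-methylpropyl)-3,4-dihydro-2H-pyrano[3,2-c]quinoline-2,5(6H)-dione | COc1ccc2c3c(c(=O)n(C)c2c1OC)[C@@H](CC(C)C)CC(=O)O3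
F2 | step 5 | 4-hydroxy-3-[(4S)-2-hydroxy-3-(hydroxymethyl)-2,6-dimethylheptan-4-yl]-7,8-dimethoxy-1-methylquinolin-2(1H)-one | COc1ccc2c(O)c(c(=O)n(C)c2c1OC)[C@@H](CC(C)C)C(CO)C(C)(C)O
F3 | step 6 | 3-hydroxy-2-[(1S)-1-(4-hydroxy-7,8-dimethoxy-1-methyl-2-oxo-1,2-dihydroquinolin-3-yl)-3-methylbutyl]-3-methylbutanoic acid | COc1ccc2c(O)c(c(=O)n(C)c2c1OC)[C@@H](CC(C)C)C(C(=O)O)C(C)(C)O
F4 | step 6 | 3-[(4S)-2,6-dimethylhept-2-en-4-yl]-4-hydroxy-7,8-dimethoxy-1-methylquinolin-2(1H)-one | COc1ccc2c(O)c(c(=O)n(C)c2c1OC)[C@@H](CC(C)C)C=C(C)C
F5 | step 6 | 3-(ethoxymethylidene)-7,8-dimethoxy-1-methylquinoline-2,4(1H,3H)-dione | CCOC=C1C(=O)c2ccc(OC)c(OC)c2N(C)C1=O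
F6 | step 6 | 3-[({3-[(4S)-2,6-dimethylhept-2-en-4-yl]-7,8-dimethoxy-1-methyl-2-oxo-1,2-dihydroquinolin-4-yl}oxy)methylidene]-7,8-dimethoxy-1-methylquinoline-2,4(1H,3H)-dione | COc1ccc2c(OC=C3C(=O)c4ccc(OC)c(OC)c4N(C)C3=O)c(c(=O)n(C)c2c1OC)[C@@H](CC(C)C)C=C(C)C
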